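Ring positions are given in flavan numbering (O1, C2, C3, C4, C4a, C5–C8, C8a; ring A = benzo ring, ring B = C2 aryl, ring C = pyran), also for open-chain precursors. Compound numbers are those of the steps and the compound list below.

## Analysis of the target

Target 27 is a flavan-3-ol ester: a chroman whose ring A carries hydroxyls at C5 and C7, whose ring C carries the 3,4,5-trihydroxyphenyl ring B at C2 and a 4-hydroxybenzoyloxy group at C3. The only stereocentres are the adjacent C2 and C3, both R, which places ring B and the ester oxygen cis on ring C. This is the less stable arrangement, so it has to be made under kinetic control. Six free phenols (above all the pyrogallol ring B) make the compound sensitive to air and base, and C2 is a benzylic ether carbon that can ionise. The difficulties are the cis relationship in one absolute configuration, the regiochemistry of attaching C4 to an electron-rich ring A, and acylation of O3 alone among seven oxygen functions. The last point requires every phenol to be masked by a group that leaves under neutral conditions, so benzyl ethers are used throughout. The strategy rests on the pattern of ring A: oxygen at C5, C7 and C8a, and the single carbon substituent C4 on C4a between the C5 and C8a oxygens. That is the pattern formed when the vinylketene from a 3-alkoxycyclobutenone combines with an alkyne bearing oxygen on one carbon and the C4 chain on the other. Ring A can therefore be built around a side chain that already holds both stereocentres.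

## Retrosynthetic reasoning

27 is traced to hexabenzyl ether 26 by cleavage of six O–benzyl bonds; hydrogenolysis is neutral and spares the ester and both stereocentres. 26 is cut at the ester C–O bond into chromanol 24 and acid chloride 25, so the acyl group enters when O3 is the only free hydroxyl.

24 comes from acetal 23, and 23 from phenol 22 by O-benzylation at C5. This extra operation is needed because ring closure leaves one ring A phenol free, and a phenol would be acylated in preference to the hindered O3.

22 is disconnected at O1–C2 to triol 21. The bond is cut here because C2 is a carbinol carbon that can be displaced with inversion, so the erythro chain gives the cis ring. The forward Mitsunobu closure has to be an SN2 process. The two phenols of 21 flanking the chain are equivalent, so no regiochemical question arises.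

21 is the desilylated form of phenol 20, and 20 is taken apart at three ring A bonds (C4a–C8a, C5–C6, C8–C8a) into siloxyalkyne 13 and cyclobutenone 15. Cutting here removes ring A altogether and leaves an acyclic chain with no arene to control. The forward benzannulation must put the chain-bearing alkyne carbon on the ketene carbonyl carbon.

13 is traced by removal of the ynol oxygen to terminal alkyne 10, which comes via 9 and 8 from epoxide 5 and alkyne 6 (as its lithio form 7). The bond cut is C4–C4a, made forward by SN2 opening of the oxirane at its unsubstituted carbon, which cannot disturb either stereocentre.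

5 is the silyl ether of epoxy alcohol 4, which is obtained from racemic allylic alcohol 3 by Sharpless kinetic resolution. This single operation selects the C2 precursor centre and creates the C3 centre with the erythro relationship. 3 is cut at the C2–C3 bond into aldehyde 1 and Grignard reagent 2.

15 is related to commercial 14 by exchange of its ethoxy group for a benzyloxy group, because the C7 oxygen must be released by the final hydrogenolysis.

## Alternatives that were turned down

Alternative 1: The C3=C4 double bond of a flav-3-ene is disconnected.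
- **Key step:** diene A2, (3R)-3-[3,5-bis(benzyloxy)-2-ethenylphenoxy]-3-[3,4,5-tris(benzyloxy)phenyl]prop-1-en-2-yl 4-(benzyloxy)benzoate, would undergo ring-closing metathesis with the second-generation Grubbs catalyst. This joins the styrene carbon C4 to the enol ester carbon C3 and gives 2H-chromenyl ester A1. A last hydrogenation would add hydrogen to C3–C4 anti to ring B (giving cis) while removing the benzyl groups.
- **For it:** the ester is carried from the start, ring A is bought complete, and the route would need roughly eight to ten steps, fewer than here.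
- **Against it:** C2 of A2 is benzylic to an electron-rich ring, allylic, and the carbinol carbon of an aryl ether. It can ionise, and A2 is an allyl aryl ether open to Claisen rearrangement into the free C8 position at the temperatures a slow enol ester metathesis needs. Making this centre enantiopure beside an enol ester is itself unsolved. In A1 the C2–O1 bond is both allylic and benzylic, so hydrogenolytic ring opening competes with the face-selective saturation that sets C3.
- **Comparison:** it is stronger on length and convergence. The chosen route keeps C2 as a configurationally stable protected carbinol until one stereospecific displacement.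

Alternative 2: The C4–C4a bond is disconnected by intramolecular arene alkylation.
- **Key step:** glycidyl aryl ether A4, (2R)-2-{(R)-[3,5-bis(benzyloxy)phenoxy][3,4,5-tris(benzyloxy)phenyl]methyl}oxirane, would come from epoxy alcohol 4 by Mitsunobu etherification with inversion. A mild acid would then make the ring A carbon ortho to O1 open the oxirane at C4, giving chromanol A3, which is identical with 24.
- **For it:** both stereocentres are in place before ring closure and come from the same epoxy alcohol as here. About six steps from 1 would suffice against fifteen, so on step economy this alternative is clearly stronger.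
- **Against it:** the arene must attack the primary terminus (6-endo). Acid-activated oxiranes open preferentially at the carbon that better carries positive charge, here C3, which gives a 2,3-dihydrobenzofuran by 5-exo closure. The acid can also ionise the C2–O1 bond of A4 or cause a hydride shift of the oxirane to a carbonyl compound. The intermolecular Mitsunobu step at a hindered, ionisable carbinol is harder than the intramolecular one used here.
- **Comparison:** the chosen strategy pays about nine extra steps. In return the C4–C4a bond is made by an unambiguous SN2 opening at the terminal carbon, and the ring A regiochemistry is fixed by bond polarity, not by a competition between ring sizes.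

Alternative 3: O1–C2 and C3–C4 are disconnected in one hetero-Diels–Alder step.
- **Key step:** a chiral phosphoric acid would dehydrate salicyl alcohol A6, 3,5-bis(benzyloxy)-2-(hydroxymethyl)phenol, to the ring A ortho-quinone methide. This would add (Z)-enol ester A7, (Z)-2-[3,4,5-tris(benzyloxy)phenyl]ethenyl 4-(benzyloxy)benzoate, to give A5, which is identical with 26.
- **For it:** it is the most convergent plan, with two fragments, the ester in place and four to five steps in all. The cis relationship would follow from the Z geometry in a suprafacial addition.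
- **Against it:** three selectivities ride on one step.
  - Regiochemistry: enol ester polarisation would put O1 on C3, and only styrene polarisation puts it on C2.
  - Diastereoselectivity: a stepwise path through the ring B stabilised benzylic cation loses the cis relationship.
  - Enantioselectivity: the quinone methide has no substituent on its methylene carbon, condenses readily with itself, and the dienophile offers the catalyst no hydrogen-bond donor.
- **Comparison:** it is far shorter. The chosen route takes its stereochemistry from a reagent-controlled epoxidation and a displacement of defined course, and confines its risk to a thermal step with no selectivity in absolute configuration to achieve.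

Key step: step 9

Assumption: 3,4,5-tris(benzyloxy)benzaldehyde, 3-ethoxycyclobut-2-en-1-one and 4-(benzyloxy)benzoyl chloride are taken as purchasable.

## Route

Step 1
Reactants: 1 3,4,5-tris(benzyloxy)benzaldehyde; 2 vinylmagnesium bromide
Product: 3 rac-1-[3,4,5-tris(benzyloxy)phenyl]prop-2-en-1-ol
Conditions: THF, 0 °C; then aq NH4Cl
Reagents that add atoms: none
Why: Grignard 1,2-addition to an aryl aldehyde forms the C2–C3 bond; the carbinol is racemic and is resolved in the next step.

Step 2
Reactants: 3 rac-1-[3,4,5-tris(benzyloxy)phenyl]prop-2-en-1-ol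
Product: 4 (S)-[(2R)-oxiran-2-yl][3,4,5-tris(benzyloxy)phenyl]methanol
Conditions: Ti(OiPr)4 (15 mol %), L-(+)-DIPT (20 mol %), t-BuOOH (0.6 equiv), 4 Å MS, CH2Cl2, −20 °C
Reagents that add atoms: tert-butyl hydroperoxide, CC(C)(C)OO
Why: Sharpless kinetic resolution: with the L-(+)-tartrate the (R)-carbinol is epoxidised fast on the face that gives the erythro epoxy alcohol, so the carbinol centre is selected by the resolution (its descriptor becomes S only through the changed CIP ranking) and the oxirane centre (R) is set by the tartrate. The slow (S)-enantiomer of 3 stays behind and is separated; at most half of 3 can be converted.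

Step 3
Reactants: 4 (S)-[(2R)-oxiran-2-yl][3,4,5-tris(benzyloxy)phenyl]methanol
Product: 5 tert-butyldimethyl{(S)-[(2R)-oxiran-2-yl][3,4,5-tris(benzyloxy)phenyl]methoxy}silane
Conditions: TBSCl, imidazole, DMF, 0 °C → rt
Reagents that add atoms: tert-butyldimethylsilyl chloride, CC(C)(C)[Si](C)(C)Cl
Why: Standard silylation of a secondary alcohol; blocking the carbinol prevents Payne rearrangement of the epoxy alkoxide in the basic step that follows.

Step 4
Reactants: 5 tert-butyldimethyl{(S)-[(2R)-oxiran-2-yl][3,4,5-tris(benzyloxy)phenyl]methoxy}silane; 6 trimethylsilylacetylene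
Product: 8 (1S,2R)-1-(tert-butyldimethylsilyloxy)-1-[3,4,5-tris(benzyloxy)phenyl]-5-(trimethylsilyl)pent-4-yn-2-ol, via lithium (trimethylsilyl)acetylide 7 (not isolated)
Conditions: 6, n-BuLi, THF, −78 °C; BF3·OEt2, then 5, −78 °C; then aq NH4Cl
Reagents that add atoms: none
Why: Yamaguchi–Hirao alkynylation: the BF3-activated oxirane is opened by the acetylide in an SN2 reaction at the unsubstituted carbon, forming the future C4–C4a bond and leaving both stereocentres untouched. The low temperature keeps the silyl group from migrating to the new alkoxide.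

Step 5
Reactants: 8 (1S,2R)-1-(tert-butyldimethylsilyloxy)-1-[3,4,5-tris(benzyloxy)phenyl]-5-(trimethylsilyl)pent-4-yn-2-ol
Product: 9 tert-butyl{[(1S,2R)-2-(methoxymethoxy)-1-[3,4,5-tris(benzyloxy)phenyl]-5-(trimethylsilyl)pent-4-yn-1-yl]oxy}dimethylsilane
Conditions: MOMCl, iPr2NEt, Bu4NI (cat.), CH2Cl2, 0 → 40 °C
Reagents that add atoms: chloromethyl methyl ether, COCCl
Why: Acetal protection of O3 under mild amine base; the methoxymethyl ether withstands strong base, peroxide, heat, fluoride and Mitsunobu conditions and is removed later by acid, when all phenols are benzylated.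

Step 6
Reactants: 9 tert-butyl{[(1S,2R)-2-(methoxymethoxy)-1-[3,4,5-tris(benzyloxy)phenyl]-5-(trimethylsilyl)pent-4-yn-1-yl]oxy}dimethylsilane
Product: 10 tert-butyl{[(1S,2R)-2-(methoxymethoxy)-1-[3,4,5-tris(benzyloxy)phenyl]pent-4-yn-1-yl]oxy}dimethylsilane
Conditions: K2CO3 (cat.), MeOH/THF, rt
Reagents that add atoms: none
Why: Methoxide-catalysed protodesilylation of the alkynylsilane; the secondary alkyl silyl ether and the acetal are inert to these conditions.

Step 7
Reactants: 10 tert-butyl{[(1S,2R)-2-(methoxymethoxy)-1-[3,4,5-tris(benzyloxy)phenyl]pent-4-yn-1-yl]oxy}dimethylsilane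
Product: 13 (4R,5S)-5-(tert-butyldimethylsilyloxy)-4-(methoxymethoxy)-5-[3,4,5-tris(benzyloxy)phenyl]-1-(triisopropylsilyloxy)pent-1-yne, via lithium acetylide 11 (not isolated), via lithium ynolate 12 (not isolated)
Conditions: n-BuLi, THF, −78 °C; LiOOtBu (from t-BuOOH and LiN(SiMe3)2), −78 → 0 °C; TIPSOTf, −78 → 0 °C; Et3N-deactivated silica
Reagents that add atoms: tert-butyl hydroperoxide, CC(C)(C)OO; triisopropylsilyl trifluoromethanesulfonate, CC(C)[Si](OS(=O)(=O)C(F)(F)F)(C(C)C)C(C)C
Why: Oxidation of a lithium acetylide by lithium tert-butyl peroxide (electrophilic oxygen transfer) gives the ynolate, and the bulky silyl triflate silylates it on oxygen, not on carbon, to give the ynol silyl ether. Ethers, acetal and alkyl silyl ether do not react with these reagents at or below 0 °C.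

Step 8
Reactants: 14 3-ethoxycyclobut-2-en-1-one
Product: 15 3-(benzyloxy)cyclobut-2-en-1-one
Conditions: BnOH (3 equiv), TsOH·H2O (2 mol %), PhMe, 50 °C, reduced pressure (removal of EtOH)
Reagents that add atoms: benzyl alcohol, OCc1ccccc1
Why: Acid-catalysed alkoxy exchange of a vinylogous ester by addition–elimination at C3, driven by removal of the volatile alcohol; the benzyl group makes the future C7 oxygen removable by hydrogenolysis.

Step 9
Reactants: 13 (4R,5S)-5-(tert-butyldimethylsilyloxy)-4-(methoxymethoxy)-5-[3,4,5-tris(benzyloxy)phenyl]-1-(triisopropylsilyloxy)pent-1-yne; 15 3-(benzyloxy)cyclobut-2-en-1-one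
Product: 20 5-(benzyloxy)-2-[(2R,3S)-3-(tert-butyldimethylsilyloxy)-2-(methoxymethoxy)-3-[3,4,5-tris(benzyloxy)phenyl]propyl]-3-(triisopropylsilyloxy)phenol, via vinylketene 16 (not isolated), via vinylcyclobutenone 17 (not isolated), via dienylketene 18 (not isolated), via cyclohexadienone 19 (not isolated)
Conditions: 15 (2 equiv), PhMe, 80 → 110 °C, sealed tube, argon
Reagents that add atoms: none
Why: Heat opens 15 by four-electron electrocyclic ring opening to vinylketene 16, and the nucleophilic chain-bearing carbon of ynol silyl ether 13 adds to the ketene carbonyl carbon in a [2+2] cycloaddition that gives 17 (bonds C4a–C8a and C5–C6). 17 opens by a second four-electron electrocyclic step to dienylketene 18, ring A closes by thermal six-electron disrotatory electrocyclisation (bond C8–C8a) to dienone 19, and tautomerisation gives phenol 20. The closest known reaction is the Danheiser benzannulation of cyclobutenones with siloxyalkynes to resorcinol monosilyl ethers; the donor-substituted cyclobutenone is the unusual partner, so a higher temperature than for 3-alkylcyclobutenones is planned. The ketene oxygen becomes the C8a hydroxyl, the siloxy carbon becomes C5, the benzyloxy carbon C7, and the chain sits on C4a. No stereocentre is formed: the sp3 ring carbon of 17 is transient, and the two chain centres are remote and not epimerisable under neutral thermal conditions. The selectivity needed is the regiochemistry of the [2+2] step, secured by the polarisation of the O–C≡C unit; a direct [4+2] addition of 16 to 13 would give the same constitution. The ketene must also add to the alkyne faster than it acylates the phenol formed, which is why 15 is used in excess.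

Step 10
Reactants: 20 5-(benzyloxy)-2-[(2R,3S)-3-(tert-butyldimethylsilyloxy)-2-(methoxymethoxy)-3-[3,4,5-tris(benzyloxy)phenyl]propyl]-3-(triisopropylsilyloxy)phenol
Product: 21 5-(benzyloxy)-2-[(2R,3S)-3-hydroxy-2-(methoxymethoxy)-3-[3,4,5-tris(benzyloxy)phenyl]propyl]benzene-1,3-diol
Conditions: TBAF, AcOH (3 equiv each), THF, rt → 45 °C, argon
Reagents that add atoms: none
Why: Fluoride cleaves both the aryl and the benzylic alkyl silyl ether (Si–F bond formation); the acetic acid buffer protects the electron-rich resorcinol from base and air. The two phenols flanking the chain become equivalent.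

Step 11
Reactants: 21 5-(benzyloxy)-2-[(2R,3S)-3-hydroxy-2-(methoxymethoxy)-3-[3,4,5-tris(benzyloxy)phenyl]propyl]benzene-1,3-diol
Product: 22 (2R,3R)-7-(benzyloxy)-3-(methoxymethoxy)-2-[3,4,5-tris(benzyloxy)phenyl]chroman-5-ol
Conditions: PPh3, DIAD (betaine pre-formed), THF (0.01 M), 0 °C → rt
Reagents that add atoms: none
Why: Intramolecular Mitsunobu etherification: a phenol displaces the alkoxyphosphonium group at the benzylic carbon in a 6-exo-tet SN2 closure of ring C, inverting C2 (S to R), so the erythro chain gives the cis chroman; C3 is not touched. The adjacent C–O bond disfavours ionisation at C2.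

Step 12
Reactants: 22 (2R,3R)-7-(benzyloxy)-3-(methoxymethoxy)-2-[3,4,5-tris(benzyloxy)phenyl]chroman-5-ol
Product: 23 (2R,3R)-5,7-bis(benzyloxy)-3-(methoxymethoxy)-2-[3,4,5-tris(benzyloxy)phenyl]chroman
Conditions: BnBr, K2CO3, DMF, rt
Reagents that add atoms: benzyl bromide, BrCc1ccccc1
Why: Williamson etherification of the remaining C5 phenol, which would otherwise be acylated before the hindered O3 in step 14.

Step 13
Reactants: 23 (2R,3R)-5,7-bis(benzyloxy)-3-(methoxymethoxy)-2-[3,4,5-tris(benzyloxy)phenyl]chroman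
Product: 24 (2R,3R)-5,7-bis(benzyloxy)-2-[3,4,5-tris(benzyloxy)phenyl]chroman-3-ol
Conditions: HCl (cat., in MeOH), MeOH/THF, 45 °C
Reagents that add atoms: none
Why: Acid-catalysed acetal exchange transfers the methoxymethyl group to methanol; benzyl ethers are stable, and the acid is kept dilute so that the C2–O1 bond does not ionise.

Step 14
Reactants: 24 (2R,3R)-5,7-bis(benzyloxy)-2-[3,4,5-tris(benzyloxy)phenyl]chroman-3-ol; 25 4-(benzyloxy)benzoyl chloride
Product: 26 (2R,3R)-5,7-bis(benzyloxy)-2-[3,4,5-tris(benzyloxy)phenyl]chroman-3-yl 4-(benzyloxy)benzoate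
Conditions: DMAP (cat.), Et3N, CH2Cl2, 0 °C → rt
Reagents that add atoms: none
Why: DMAP-catalysed acylation of the only free hydroxyl; acylation at oxygen does not affect the C3 configuration.

Step 15
Reactants: 26 (2R,3R)-5,7-bis(benzyloxy)-2-[3,4,5-tris(benzyloxy)phenyl]chroman-3-yl 4-(benzyloxy)benzoate
Product: 27 (2R,3R)-5,7-dihydroxy-2-(3,4,5-trihydroxyphenyl)chroman-3-yl 4-hydroxybenzoate (epigallocatechin 3-O-(4-hydroxybenzoate))
Conditions: H2 (1 atm), Pd(OH)2/C, THF/MeOH, rt; work-up under argon
Reagents that add atoms: none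
Why: Catalytic hydrogenolysis removes all six benzyl ethers under neutral conditions; the ester and the cyclic C2–O1 aryl ether should remain, so both stereocentres are preserved.

## Compound list

1 | 3,4,5-tris(benzyloxy)benzaldehyde | O=Cc1cc(OCc2ccccc2)c(OCc2ccccc2)c(OCc2ccccc2)c1 | starting material
2 | vinylmagnesium bromide | C=C[Mg]Br | starting material
3 | rac-1-[3,4,5-tris(benzyloxy)phenyl]prop-2-en-1-ol | C=CC(O)c1cc(OCc2ccccc2)c(OCc2ccccc2)c(OCc2ccccc2)c1 | intermediate
4 | (S)-[(2R)-oxiran-2-yl][3,4,5-tris(benzyloxy)phenyl]methanol | C1O[C@H]1[C@@H](O)c1cc(OCc2ccccc2)c(OCc2ccccc2)c(OCc2ccccc2)c1 | intermediate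
5 | tert-butyldimethyl{(S)-[(2R)-oxiran-2-yl][3,4,5-tris(benzyloxy)phenyl]methoxy}silane | C1O[C@H]1[C@@H](O[Si](C)(C)C(C)(C)C)c1cc(OCc2ccccc2)c(OCc2ccccc2)c(OCc2ccccc2)c1 | intermediate
6 | trimethylsilylacetylene | C#C[Si](C)(C)C | starting material
7 | lithium (trimethylsilyl)acetylide | [Li]C#C[Si](C)(C)C | intermediate
8 | (1S,2R)-1-(tert-butyldimethylsilyloxy)-1-[3,4,5-tris(benzyloxy)phenyl]-5-(trimethylsilyl)pent-4-yn-2-ol | C[Si](C)(C)C#CC[C@@H](O)[C@@H](O[Si](C)(C)C(C)(C)C)c1cc(OCc2ccccc2)c(OCc2ccccc2)c(OCc2ccccc2)c1 | intermediate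
9 | tert-butyl{[(1S,2R)-2-(methoxymethoxy)-1-[3,4,5-tris(benzyloxy)phenyl]-5-(trimethylsilyl)pent-4-yn-1-yl]oxy}dimethylsilane | C[Si](C)(C)C#CC[C@@H](OCOC)[C@@H](O[Si](C)(C)C(C)(C)C)c1cc(OCc2ccccc2)c(OCc2ccccc2)c(OCc2ccccc2)c1 | intermediate
10 | tert-butyl{[(1S,2R)-2-(methoxymethoxy)-1-[3,4,5-tris(benzyloxy)phenyl]pent-4-yn-1-yl]oxy}dimethylsilane | C#CC[C@@H](OCOC)[C@@H](O[Si](C)(C)C(C)(C)C)c1cc(OCc2ccccc2)c(OCc2ccccc2)c(OCc2ccccc2)c1 | intermediate
11 | {(4R,5S)-5-(tert-butyldimethylsilyloxy)-4-(methoxymethoxy)-5-[3,4,5-tris(benzyloxy)phenyl]pent-1-yn-1-yl}lithium | [Li]C#CC[C@@H](OCOC)[C@@H](O[Si](C)(C)C(C)(C)C)c1cc(OCc2ccccc2)c(OCc2ccccc2)c(OCc2ccccc2)c1 | intermediate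
12 | lithium (4R,5S)-5-(tert-butyldimethylsilyloxy)-4-(methoxymethoxy)-5-[3,4,5-tris(benzyloxy)phenyl]pent-1-yn-1-olate | [Li]OC#CC[C@@H](OCOC)[C@@H](O[Si](C)(C)C(C)(C)C)c1cc(OCc2ccccc2)c(OCc2ccccc2)c(OCc2ccccc2)c1 | intermediate
13 | (4R,5S)-5-(tert-butyldimethylsilyloxy)-4-(methoxymethoxy)-5-[3,4,5-tris(benzyloxy)phenyl]-1-(triisopropylsilyloxy)pent-1-yne | CC(C)[Si](C(C)C)(C(C)C)OC#CC[C@@H](OCOC)[C@@H](O[Si](C)(C)C(C)(C)C)c1cc(OCc2ccccc2)c(OCc2ccccc2)c(OCc2ccccc2)c1 | intermediate
14 | 3-ethoxycyclobut-2-en-1-one | CCOC1=CC(=O)C1 | starting material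
15 | 3-(benzyloxy)cyclobut-2-en-1-one | O=C1C=C(OCc2ccccc2)C1 | intermediate
16 | 3-(benzyloxy)buta-1,3-dien-1-one | O=C=CC(=C)OCc1ccccc1 | intermediate
17 | 4-[1-(benzyloxy)ethenyl]-2-[(2R,3S)-3-(tert-butyldimethylsilyloxy)-2-(methoxymethoxy)-3-[3,4,5-tris(benzyloxy)phenyl]propyl]-3-(triisopropylsilyloxy)cyclobut-2-en-1-one | O=C1C(C[C@@H](OCOC)[C@@H](O[Si](C)(C)C(C)(C)C)c2cc(OCc3ccccc3)c(OCc3ccccc3)c(OCc3ccccc3)c2)=C(O[Si](C(C)C)(C(C)C)C(C)C)C1C(=C)OCc1ccccc1 | intermediate
18 | (3E)-5-(benzyloxy)-2-[(2R,3S)-3-(tert-butyldimethylsilyloxy)-2-(methoxymethoxy)-3-[3,4,5-tris(benzyloxy)phenyl]propyl]-3-(triisopropylsilyloxy)hexa-1,3,5-trien-1-one | O=C=C(C[C@@H](OCOC)[C@@H](O[Si](C)(C)C(C)(C)C)c1cc(OCc2ccccc2)c(OCc2ccccc2)c(OCc2ccccc2)c1)/C(O[Si](C(C)C)(C(C)C)C(C)C)=C\C(=C)OCc1ccccc1 | intermediate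
19 | 5-(benzyloxy)-2-[(2R,3S)-3-(tert-butyldimethylsilyloxy)-2-(methoxymethoxy)-3-[3,4,5-tris(benzyloxy)phenyl]propyl]-3-(triisopropylsilyloxy)cyclohexa-2,4-dien-1-one | O=C1CC(OCc2ccccc2)=CC(O[Si](C(C)C)(C(C)C)C(C)C)=C1C[C@@H](OCOC)[C@@H](O[Si](C)(C)C(C)(C)C)c1cc(OCc2ccccc2)c(OCc2ccccc2)c(OCc2ccccc2)c1 | intermediate
20 | 5-(benzyloxy)-2-[(2R,3S)-3-(tert-butyldimethylsilyloxy)-2-(methoxymethoxy)-3-[3,4,5-tris(benzyloxy)phenyl]propyl]-3-(triisopropylsilyloxy)phenol | CC(C)[Si](C(C)C)(C(C)C)Oc1cc(OCc2ccccc2)cc(O)c1C[C@@H](OCOC)[C@@H](O[Si](C)(C)C(C)(C)C)c1cc(OCc2ccccc2)c(OCc2ccccc2)c(OCc2ccccc2)c1 | intermediate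
21 | 5-(benzyloxy)-2-[(2R,3S)-3-hydroxy-2-(methoxymethoxy)-3-[3,4,5-tris(benzyloxy)phenyl]propyl]benzene-1,3-diol | Oc1cc(OCc2ccccc2)cc(O)c1C[C@@H](OCOC)[C@@H](O)c1cc(OCc2ccccc2)c(OCc2ccccc2)c(OCc2ccccc2)c1 | intermediate
22 | (2R,3R)-7-(benzyloxy)-3-(methoxymethoxy)-2-[3,4,5-tris(benzyloxy)phenyl]chroman-5-ol | COCO[C@@H]1Cc2c(O)cc(OCc3ccccc3)cc2O[C@@H]1c1cc(OCc2ccccc2)c(OCc2ccccc2)c(OCc2ccccc2)c1 | intermediate
23 | (2R,3R)-5,7-bis(benzyloxy)-3-(methoxymethoxy)-2-[3,4,5-tris(benzyloxy)phenyl]chroman | COCO[C@@H]1Cc2c(OCc3ccccc3)cc(OCc3ccccc3)cc2O[C@@H]1c1cc(OCc2ccccc2)c(OCc2ccccc2)c(OCc2ccccc2)c1 | intermediate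
24 | (2R,3R)-5,7-bis(benzyloxy)-2-[3,4,5-tris(benzyloxy)phenyl]chroman-3-ol | O[C@@H]1Cc2c(OCc3ccccc3)cc(OCc3ccccc3)cc2O[C@@H]1c1cc(OCc2ccccc2)c(OCc2ccccc2)c(OCc2ccccc2)c1 | intermediate
25 | 4-(benzyloxy)benzoyl chloride | O=C(Cl)c1ccc(OCc2ccccc2)cc1 | starting material
26 | (2R,3R)-5,7-bis(benzyloxy)-2-[3,4,5-tris(benzyloxy)phenyl]chroman-3-yl 4-(benzyloxy)benzoate | O=C(O[C@@H]1Cc2c(OCc3ccccc3)cc(OCc3ccccc3)cc2O[C@@H]1c1cc(OCc2ccccc2)c(OCc2ccccc2)c(OCc2ccccc2)c1)c1ccc(OCc2ccccc2)cc1 | intermediate
27 | (2R,3R)-5,7-dihydroxy-2-(3,4,5-trihydroxyphenyl)chroman-3-yl 4-hydroxybenzoate | O=C(O[C@@H]1Cc2c(O)cc(O)cc2O[C@@H]1c1cc(O)c(O)c(O)c1)c1ccc(O)cc1 | target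

## Step count and least certain steps

Total: 15 steps. Longest linear sequence: 14 steps (steps 1–7 and 9–15, from 1); step 8 is a one-step side branch.

**Step 9 (key step).** The alkoxy group stabilises the cyclobutenone as a vinylogous ester, so ring opening to 16 may be slow. At the temperature then needed, the ketene may be consumed by acylating the phenol of 20 or by self-addition, and the ynol silyl ether may suffer a thermal silyl shift. Acylated phenol can be returned by brief methanolysis, but a failure of ring opening cannot be cured by conditions. The fallback sets out from epoxide 5 and returns at 23; ring A is introduced as a preformed arene.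
- 3,5-Bis(benzyloxy)phenol would be protected with SEMCl/iPr2NEt as {2-[(3,5-bis(benzyloxy)phenoxy)methoxy]ethyl}trimethylsilane F1.
- Directed ortho-lithiation of this (n-BuLi, THF, 0 °C) beside the acetal oxygen, then BF3·OEt2-promoted opening of 5 at its terminal carbon at −78 °C, would give (1S,2R)-3-[2,4-bis(benzyloxy)-6-{[2-(trimethylsilyl)ethoxy]methoxy}phenyl]-1-(tert-butyldimethylsilyloxy)-1-[3,4,5-tris(benzyloxy)phenyl]propan-2-ol F2.
- MOMCl/iPr2NEt would give tert-butyl{[(1S,2R)-3-[2,4-bis(benzyloxy)-6-{[2-(trimethylsilyl)ethoxy]methoxy}phenyl]-2-(methoxymethoxy)-1-[3,4,5-tris(benzyloxy)phenyl]propyl]oxy}dimethylsilane F3.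
- TBAF in THF/DMPU at 60 °C would remove the aryl acetal and the silyl ether to give 3,5-bis(benzyloxy)-2-[(2R,3S)-3-hydroxy-2-(methoxymethoxy)-3-[3,4,5-tris(benzyloxy)phenyl]propyl]phenol F4.
- The Mitsunobu closure of step 11 (PPh3, DIAD) applied to this phenol would give 23 directly.

**Step 8.** Acid and alcohol may cleave the strained ring (addition to the carbonyl group and retro-Claisen opening to acetoacetate-type products) in competition with the exchange at C3. The fallback sets out from 14 and returns at 15. Hydrolysis with dilute aqueous HCl would give cyclobutane-1,3-dione F5, and this strongly acidic enol would be O-benzylated with phenyldiazomethane in Et2O at 0 °C.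

**Step 11.** Two processes threaten the closure:
- Ionisation of the activated benzylic carbon (the para benzyloxy group of ring B stabilises the cation) would let part of the material close without inversion and erode the cis configuration at C2.
- The azodicarboxylate may aminate the very electron-rich ring A.

The fallback sets out from 21 and returns at 24; the leaving group becomes a tethered acyloxonium ion and no azo reagent is present.
- Dilute HCl in MeOH at 0 °C → rt would remove the acetal to give 5-(benzyloxy)-2-[(2R,3S)-2,3-dihydroxy-3-[3,4,5-tris(benzyloxy)phenyl]propyl]benzene-1,3-diol F6.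
- HC(OEt)3 with PPTS in ClCH2CH2Cl (rt → 60 °C) would convert the diol into a cyclic orthoester that a phenol opens at the benzylic carbon with inversion, giving (2R,3R)-7-(benzyloxy)-5-hydroxy-2-[3,4,5-tris(benzyloxy)phenyl]chroman-3-yl formate F7.
- K2CO3 in MeOH would give (2R,3R)-7-(benzyloxy)-2-[3,4,5-tris(benzyloxy)phenyl]chroman-3,5-diol F8.
- Selective benzylation of the phenol (BnBr, K2CO3, acetone) would give 24.

**Step 2.** Epoxidation of a monosubstituted olefin is slow. The rate difference between the enantiomers may then be too small for a clean resolution, and the titanium Lewis acid may open the product on long exposure. The fallback sets out from 3 and returns at 4; it separates the enantiomers before the oxidation.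
- Candida antarctica lipase B with vinyl acetate would acylate the (R)-enantiomer to (R)-1-[3,4,5-tris(benzyloxy)phenyl]prop-2-en-1-yl acetate F9.
- K2CO3 in MeOH would release (R)-1-[3,4,5-tris(benzyloxy)phenyl]prop-2-en-1-ol F10.
- Hydroxyl-directed epoxidation with VO(acac)2 and t-BuOOH, which favours the erythro product, would give 4 after separation of the minor diastereomer.

## Further compounds

F1 | step 9 | {2-[(3,5-bis(benzyloxy)phenoxy)methoxy]ethyl}trimethylsilane | C[Si](C)(C)CCOCOc1cc(OCc2ccccc2)cc(OCc2ccccc2)c1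
F2 | step 9 | (1S,2R)-3-[2,4-bis(benzyloxy)-6-{[2-(trimethylsilyl)ethoxy]methoxy}phenyl]-1-(tert-butyldimethylsilyloxy)-1-[3,4,5-tris(benzyloxy)phenyl]propan-2-ol | C[Si](C)(C)CCOCOc1cc(OCc2ccccc2)cc(OCc2ccccc2)c1C[C@@H](O)[C@@H](O[Si](C)(C)C(C)(C)C)c1cc(OCc2ccccc2)c(OCc2ccccc2)c(OCc2ccccc2)c1
F3 | step 9 | tert-butyl{[(1S,2R)-3-[2,4-bis(benzyloxy)-6-{[2-(trimethylsilyl)ethoxy]methoxy}phenyl]-2-(methoxymethoxy)-1-[3,4,5-tris(benzyloxy)phenyl]propyl]oxy}dimethylsilane | C[Si](C)(C)CCOCOc1cc(OCc2ccccc2)cc(OCc2ccccc2)c1C[C@@H](OCOC)[C@@H](O[Si](C)(C)C(C)(C)C)c1cc(OCc2ccccc2)c(OCc2ccccc2)c(OCc2ccccc2)c1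
F4 | step 9 | 3,5-bis(benzyloxy)-2-[(2R,3S)-3-hydroxy-2-(methoxymethoxy)-3-[3,4,5-tris(benzyloxy)phenyl]propyl]phenol | Oc1cc(OCc2ccccc2)cc(OCc2ccccc2)c1C[C@@H](OCOC)[C@@H](O)c1cc(OCc2ccccc2)c(OCc2ccccc2)c(OCc2ccccc2)c1
F5 | step 8 | cyclobutane-1,3-dione | O=C1CC(=O)C1
F6 | step 11 | 5-(benzyloxy)-2-[(2R,3S)-2,3-dihydroxy-3-[3,4,5-tris(benzyloxy)phenyl]propyl]benzene-1,3-diol | Oc1cc(OCc2ccccc2)cc(O)c1C[C@@H](O)[C@@H](O)c1cc(OCc2ccccc2)c(OCc2ccccc2)c(OCc2ccccc2)c1
F7 | step 11 | (2R,3R)-7-(benzyloxy)-5-hydroxy-2-[3,4,5-tris(benzyloxy)phenyl]chroman-3-yl formate | O=CO[C@@H]1Cc2c(O)cc(OCc3ccccc3)cc2O[C@@H]1c1cc(OCc2ccccc2)c(OCc2ccccc2)c(OCc2ccccc2)c1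
F8 | step 11 | (2R,3R)-7-(benzyloxy)-2-[3,4,5-tris(benzyloxy)phenyl]chroman-3,5-diol | O[C@@H]1Cc2c(O)cc(OCc3ccccc3)cc2O[C@@H]1c1cc(OCc2ccccc2)c(OCc2ccccc2)c(OCc2ccccc2)c1
F9 | step 2 | (R)-1-[3,4,5-tris(benzyloxy)phenyl]prop-2-en-1-yl acetate | C=C[C@@H](OC(C)=O)c1cc(OCc2ccccc2)c(OCc2ccccc2)c(OCc2ccccc2)c1
F10 | step 2 | (R)-1-[3,4,5-tris(benzyloxy)phenyl]prop-2-en-1-ol | C=C[C@@H](O)c1cc(OCc2ccccc2)c(OCc2ccccc2)c(OCc2ccccc2)c1
A1 | alternative 1 | (R)-5,7-bis(benzyloxy)-2-[3,4,5-tris(benzyloxy)phenyl]-2H-chromen-3-yl 4-(benzyloxy)benzoate | O=C(OC1=Cc2c(OCc3ccccc3)cc(OCc3ccccc3)cc2O[C@@H]1c1cc(OCc2ccccc2)c(OCc2ccccc2)c(OCc2ccccc2)c1)c1ccc(OCc2ccccc2)cc1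
A2 | alternative 1 | (3R)-3-[3,5-bis(benzyloxy)-2-ethenylphenoxy]-3-[3,4,5-tris(benzyloxy)phenyl]prop-1-en-2-yl 4-(benzyloxy)benzoate | C=Cc1c(OCc2ccccc2)cc(OCc2ccccc2)cc1O[C@@H](C(=C)OC(=O)c1ccc(OCc2ccccc2)cc1)c1cc(OCc2ccccc2)c(OCc2ccccc2)c(OCc2ccccc2)c1
A3 | alternative 2 | (2R,3R)-5,7-bis(benzyloxy)-2-[3,4,5-tris(benzyloxy)phenyl]chroman-3-ol | O[C@@H]1Cc2c(OCc3ccccc3)cc(OCc3ccccc3)cc2O[C@@H]1c1cc(OCc2ccccc2)c(OCc2ccccc2)c(OCc2ccccc2)c1
A4 | alternative 2 | (2R)-2-{(R)-[3,5-bis(benzyloxy)phenoxy][3,4,5-tris(benzyloxy)phenyl]methyl}oxirane | C1O[C@H]1[C@H](Oc1cc(OCc2ccccc2)cc(OCc2ccccc2)c1)c1cc(OCc2ccccc2)c(OCc2ccccc2)c(OCc2ccccc2)c1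
A5 | alternative 3 | (2R,3R)-5,7-bis(benzyloxy)-2-[3,4,5-tris(benzyloxy)phenyl]chroman-3-yl 4-(benzyloxy)benzoate | O=C(O[C@@H]1Cc2c(OCc3ccccc3)cc(OCc3ccccc3)cc2O[C@@H]1c1cc(OCc2ccccc2)c(OCc2ccccc2)c(OCc2ccccc2)c1)c1ccc(OCc2ccccc2)cc1
A6 | alternative 3 | 3,5-bis(benzyloxy)-2-(hydroxymethyl)phenol | OCc1c(O)cc(OCc2ccccc2)cc1OCc1ccccc1
A7 | alternative 3 | (Z)-2-[3,4,5-tris(benzyloxy)phenyl]ethenyl 4-(benzyloxy)benzoate | O=C(O/C=C\c1cc(OCc2ccccc2)c(OCc2ccccc2)c(OCc2ccccc2)c1)c1ccc(OCc2ccccc2)cc1
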